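**Retrosynthetic overview**

1. Cut the side-chain ester: spiroketal-lactone core alcohol plus O-silylated (S)-3-hydroxy-2,2-dimethylbutanoic acid (fragment D, from methyl acetoacetate).
2. Open the spiroketal lactone to a γ-keto ester with a pendant CH2OH; cut its ketone by Fukuyama coupling into a bicyclic thioester and the zinc reagent of the Roche-ester iodide (fragment C).
3. Form the bicyclo[3.1.1]heptane (cyclobutane and six-membered ring together) by intramolecular vinylketene–alkene [2+2]; the bridge carbonyl is then excised.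
4. Assemble the acyclic acid by Z-selective Wittig reaction of a phosphonium salt (fragment A, stereocentre from Brown allylation) with an α-silyloxy ketone (fragment B).
5. Ring order: carbobicycle first, then tetrahydrofuran hemiketal, then γ-lactone (spiroketal) last.

Assumption: the spiro-ketal centre of the target is the thermodynamically favoured epimer, so it is set by acid equilibration in step 20.

Abbreviations: TBS = tert-butyldimethylsilyl, PMB = 4-methoxybenzyl, TES = triethylsilyl.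

**Fragment A**

Step 1
Reactants: 1 methyl 3-methylbut-2-enoate
Product: 2 methyl (2E)-3-methyl-4-oxobut-2-enoate
Conditions: SeO2 (1.2 equiv), 1,4-dioxane, reflux
Reagents that add atoms: selenium dioxide O=[Se]=O
Why: Riley allylic oxidation attacks the methyl trans to the ester, giving the (E)-enal and leaving the methyl cis to the ester that is needed later for vinylketene formation.

Step 2
Reactants: 2 methyl (2E)-3-methyl-4-oxobut-2-enoate
Product: 4 methyl (2E,4S)-4-hydroxy-3-methylhepta-2,6-dienoate, via diisopinocampheylborinate 3 (not isolated)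
Conditions: (−)-Ipc2B(allyl) (from (+)-α-pinene, salt-free), Et2O, −78 °C; then HOCH2CH2NH2, rt
Reagents that add atoms: (−)-B-allyldiisopinocampheylborane C=CCB([C@@H]1C[C@@H]2C[C@H]([C@H]1C)C2(C)C)[C@@H]1C[C@@H]2C[C@H]([C@H]1C)C2(C)C
Why: Brown asymmetric allylboration through a chair Zimmerman–Traxler transition state delivers allyl to the Si face of the aldehyde, setting the (4S) carbinol (the future C3–O centre) as it does for benzaldehyde.

Step 3
Reactants: 4 methyl (2E,4S)-4-hydroxy-3-methylhepta-2,6-dienoate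
Product: 5 methyl (2E,4S)-4-(TBSO)-3-methylhepta-2,6-dienoate
Conditions: TBSCl, imidazole, DMF, rt
Reagents that add atoms: tert-butyldimethylsilyl chloride CC(C)(C)[Si](C)(C)Cl
Why: Standard silyl ether protection of the secondary allylic alcohol, with no change at the stereocentre.

Step 4
Reactants: 5 methyl (2E,4S)-4-(TBSO)-3-methylhepta-2,6-dienoate
Product: 7 methyl (2E,4S)-4-(TBSO)-6-hydroxy-3-methylhex-2-enoate, via ozonide 6 (not isolated)
Conditions: O3 (titrated), CH2Cl2, −78 °C; then NaBH4, MeOH, −78 to 0 °C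
Reagents that add atoms: ozone [O-][O+]=O
Why: Chemoselective ozonolysis of the electron-rich terminal alkene over the trisubstituted conjugated enoate, followed by reductive work-up to the primary alcohol.

Step 5
Reactants: 7 methyl (2E,4S)-4-(TBSO)-6-hydroxy-3-methylhex-2-enoate
Product: 8 methyl (2E,4S)-4-(TBSO)-6-iodo-3-methylhex-2-enoate
Conditions: I2, PPh3, imidazole, CH2Cl2, 0 °C to rt
Reagents that add atoms: iodine II
Why: Appel-type (Garegg–Samuelsson) iodination of an unhindered primary alcohol under neutral conditions.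

Step 6
Reactants: 8 methyl (2E,4S)-4-(TBSO)-6-iodo-3-methylhex-2-enoate
Product: 9 [(3S,4E)-3-(TBSO)-6-methoxy-4-methyl-6-oxohex-4-en-1-yl]triphenylphosphonium iodide
Conditions: PPh3, MeCN, 80 °C
Reagents that add atoms: triphenylphosphine c1ccc(cc1)P(c1ccccc1)c1ccccc1
Why: Substitution (quaternisation) of the primary iodide by the phosphine; the β,β-disubstituted enoate is inert to phosphine conjugate addition.

**Fragment B**

Step 7
Reactants: 10 but-3-en-1-ol
Product: 11 1-[(but-3-en-1-yloxy)methyl]-4-methoxybenzene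
Conditions: NaH, PMBCl, Bu4NI (cat.), THF/DMF, 0 °C to rt
Reagents that add atoms: 4-methoxybenzyl chloride COc1ccc(CCl)cc1
Why: Williamson ether synthesis installs the oxidatively removable PMB group on the future C(=O)-bearing arm.

Step 8
Reactants: 11 1-[(but-3-en-1-yloxy)methyl]-4-methoxybenzene
Product: 12 4-[(4-methoxybenzyl)oxy]butane-1,2-diol (racemic)
Conditions: OsO4 (2 mol %), N-methylmorpholine N-oxide, acetone/H2O, rt
Reagents that add atoms: N-methylmorpholine N-oxide C[N+]1([O-])CCOCC1; water O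
Why: Upjohn dihydroxylation of the terminal alkene; the new stereocentre is irrelevant because it is oxidised in step 10.

Step 9
Reactants: 12 4-[(4-methoxybenzyl)oxy]butane-1,2-diol
Product: 13 1-(TBSO)-4-[(4-methoxybenzyl)oxy]butan-2-ol (racemic)
Conditions: TBSCl (1.05 equiv), imidazole, CH2Cl2, −10 °C
Reagents that add atoms: tert-butyldimethylsilyl chloride CC(C)(C)[Si](C)(C)Cl
Why: Sterically controlled monosilylation of the primary hydroxyl of a 1,2-diol.

Step 10
Reactants: 13 1-(TBSO)-4-[(4-methoxybenzyl)oxy]butan-2-ol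
Product: 14 1-(TBSO)-4-[(4-methoxybenzyl)oxy]butan-2-one
Conditions: Dess–Martin periodinane, CH2Cl2, rt
Reagents that add atoms: none
Why: Dess–Martin oxidation is non-basic, so the β-alkoxy ketone does not eliminate.

**Union of A and B, bicycle formation**

Step 11
Reactants: 9 [(3S,4E)-3-(TBSO)-6-methoxy-4-methyl-6-oxohex-4-en-1-yl]triphenylphosphonium iodide; 14 1-(TBSO)-4-[(4-methoxybenzyl)oxy]butan-2-one
Product: 16 methyl (2E,4S,6Z)-4-(TBSO)-7-[(TBSO)methyl]-9-[(4-methoxybenzyl)oxy]-3-methylnona-2,6-dienoate, via phosphorus ylide 15 (not isolated)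
Conditions: 9, KN(SiMe3)2 (0.98 equiv), THF, −78 °C; then 14, −78 to 0 °C
Reagents that add atoms: none
Why: Wittig olefination of an α-alkoxy ketone with a non-stabilised, salt-free ylide is Z-selective for the oxygenated CH2 (expected about 10:1, separable), placing CH2OTBS cis to the chain that becomes the three-carbon bridge.

Step 12
Reactants: 16 methyl (2E,4S,6Z)-4-(TBSO)-7-[(TBSO)methyl]-9-[(4-methoxybenzyl)oxy]-3-methylnona-2,6-dienoate
Product: 17 (2E,4S,6Z)-4-(TBSO)-7-[(TBSO)methyl]-9-[(4-methoxybenzyl)oxy]-3-methylnona-2,6-dienoic acid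
Conditions: LiOH·H2O, THF/MeOH/H2O, 40 °C; then 1 M HCl to pH 4, 0 °C
Reagents that add atoms: lithium hydroxide [Li+].[OH-]
Why: Saponification of the methyl ester; silyl and PMB ethers are stable to aqueous hydroxide.

Step 13
Reactants: 17 (2E,4S,6Z)-4-(TBSO)-7-[(TBSO)methyl]-9-[(4-methoxybenzyl)oxy]-3-methylnona-2,6-dienoic acid
Product: 20 (1R,3S,5R,7S)-3-(TBSO)-7-[(TBSO)methyl]-7-{2-[(4-methoxybenzyl)oxy]ethyl}-2-methylidenebicyclo[3.1.1]heptan-6-one (3-OTBS anti to C7; CH2OTBS syn to C3), via acid chloride 18 (not isolated), via vinylketene 19 (not isolated)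
Conditions: 1-chloro-N,N,2-trimethylprop-1-en-1-amine, CH2Cl2, 0 °C to rt; evaporate; slow addition (6 h) to Et3N (5 equiv), toluene, 110 °C, 0.005 M
Reagents that add atoms: none
Why: Intramolecular ketene–alkene [2+2] cycloaddition (vinylketene by 1,4-dehydrochlorination through the methyl cis to COCl) is suprafacial on the Z-alkene, so CH2OTBS ends syn to the three-carbon bridge, and the tether folds with the C4-OTBS group away from that CH2OTBS, placing the oxygen anti to the quaternary bridge and letting the single Brown-derived centre fix both bridgeheads and the quaternary carbon.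

Step 14
Reactants: 20 (1R,3S,5R,7S)-3-(TBSO)-7-[(TBSO)methyl]-7-{2-[(4-methoxybenzyl)oxy]ethyl}-2-methylidenebicyclo[3.1.1]heptan-6-one
Product: 22 (1R,3S,5R,6S)-3-(TBSO)-6-[(TBSO)methyl]-6-{2-[(4-methoxybenzyl)oxy]ethyl}-2-methylidenebicyclo[3.1.1]heptane, via tosylhydrazone 21 (not isolated)
Conditions: TsNHNH2, EtOH, 50 °C; evaporate; catecholborane, CHCl3, 0 °C; then NaOAc·3H2O, 60 °C
Reagents that add atoms: none
Why: Caglioti–Kabalka reductive deoxygenation (hydride addition to the tosylhydrazone, sulfinate loss, N2 extrusion) is neutral, so the silyl ethers, PMB ether and non-conjugated exocyclic alkene survive and no stereocentre is touched.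

Step 15
Reactants: 22 (1R,3S,5R,6S)-3-(TBSO)-6-[(TBSO)methyl]-6-{2-[(4-methoxybenzyl)oxy]ethyl}-2-methylidenebicyclo[3.1.1]heptane
Product: 23 2-[(1R,3S,5R,6S)-3-(TBSO)-6-[(TBSO)methyl]-2-methylidenebicyclo[3.1.1]heptan-6-yl]ethan-1-ol
Conditions: DDQ, CH2Cl2/pH 7 buffer (10:1), 0 °C
Reagents that add atoms: none
Why: Oxidative PMB cleavage by benzylic hydride abstraction leaves silyl ethers and the alkene untouched.

Step 16
Reactants: 23 2-[(1R,3S,5R,6S)-3-(TBSO)-6-[(TBSO)methyl]-2-methylidenebicyclo[3.1.1]heptan-6-yl]ethan-1-ol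
Product: 24 2-[(1R,3S,5R,6S)-3-(TBSO)-6-[(TBSO)methyl]-2-methylidenebicyclo[3.1.1]heptan-6-yl]acetic acid
Conditions: TEMPO (20 mol %), PhI(OAc)2 (2.2 equiv), MeCN/H2O, rt
Reagents that add atoms: water O
Why: Oxoammonium (TEMPO/PhI(OAc)2) oxidation takes the primary alcohol through the aldehyde hydrate to the acid without affecting the alkene.

Step 17
Reactants: 24 2-[(1R,3S,5R,6S)-3-(TBSO)-6-[(TBSO)methyl]-2-methylidenebicyclo[3.1.1]heptan-6-yl]acetic acid
Product: 25 S-ethyl 2-[(1R,3S,5R,6S)-3-(TBSO)-6-[(TBSO)methyl]-2-methylidenebicyclo[3.1.1]heptan-6-yl]ethanethioate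
Conditions: EtSH, DCC, DMAP (cat.), CH2Cl2, 0 °C to rt
Reagents that add atoms: ethanethiol CCS
Why: Steglich thioesterification provides the acyl donor for the ketone-forming coupling.

**Fragment C**

Step 18
Reactants: 26 methyl (2R)-3-hydroxy-2-methylpropanoate
Product: 27 methyl (2S)-3-iodo-2-methylpropanoate
Conditions: I2, PPh3, imidazole, CH2Cl2, 0 °C to rt
Reagents that add atoms: iodine II
Why: Appel-type iodination at the primary carbon; the stereocentre is untouched and the descriptor changes only because CH2I outranks the ester.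

**Fragment coupling and spiroketal lactone**

Step 19
Reactants: 25 S-ethyl 2-[(1R,3S,5R,6S)-3-(TBSO)-6-[(TBSO)methyl]-2-methylidenebicyclo[3.1.1]heptan-6-yl]ethanethioate; 27 methyl (2S)-3-iodo-2-methylpropanoate
Product: 29 methyl (2R)-5-[(1R,3S,5R,6S)-3-(TBSO)-6-[(TBSO)methyl]-2-methylidenebicyclo[3.1.1]heptan-6-yl]-2-methyl-4-oxopentanoate, via organozinc iodide 28 (not isolated)
Conditions: 27, Zn dust (activated with BrCH2CH2Br/TMSCl), THF, 35 °C; then 25, PdCl2(PPh3)2 (5 mol %), toluene, rt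
Reagents that add atoms: none
Why: Fukuyama coupling (Pd-catalysed thioester–alkylzinc ketone synthesis) stops at the ketone and tolerates ester, silyl ethers and alkene, and the β-zincio ester cannot enolise so the (R) methyl centre is retained.

Step 20
Reactants: 29 methyl (2R)-5-[(1R,3S,5R,6S)-3-(TBSO)-6-[(TBSO)methyl]-2-methylidenebicyclo[3.1.1]heptan-6-yl]-2-methyl-4-oxopentanoate
Product: 31 (1R,3S,5R,6S)-3-hydroxy-2-methylidenebicyclo[3.1.1]heptane whose C6 is also C8 of a (3R,5R)-3-methyl-1,6-dioxaspiro[4.4]nonan-2-one (ring CH2–O syn to C3), via keto diol 30 (not isolated)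
Conditions: HF·pyridine, pyridine/THF, 0 °C to rt; concentrate; PPTS (0.2 equiv), toluene, 50 °C, 4 Å sieves
Reagents that add atoms: none
Why: Desilylation followed by acid-catalysed spiroketalisation–lactonisation (CH2OH closes the hemiketal, whose OH then displaces methanol from the ester) under equilibrating conditions, which should favour the (5R) spiro epimer with the lactone methyl cis to the tetrahydrofuran CH2 (pseudo-equatorial) and the ring oxygen anomerically disposed; the minor epimer is separated and re-equilibrated.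

**Fragment D**

Step 21
Reactants: 32 methyl 3-oxobutanoate
Product: 33 methyl 2,2-dimethyl-3-oxobutanoate
Conditions: MeI (2.5 equiv), K2CO3 (2.5 equiv), acetone, reflux
Reagents that add atoms: iodomethane CI
Why: Double C-alkylation of the β-keto ester enolate.

Step 22
Reactants: 33 methyl 2,2-dimethyl-3-oxobutanoate
Product: 34 methyl (3S)-3-hydroxy-2,2-dimethylbutanoate
Conditions: H2 (50 atm), RuCl2[(S)-BINAP] (0.5 mol %), MeOH, 50 °C
Reagents that add atoms: none
Why: Noyori asymmetric hydrogenation of a β-keto ester through the chelated Ru–BINAP complex, with the (S)-ligand giving the (S)-carbinol.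

Step 23
Reactants: 34 methyl (3S)-3-hydroxy-2,2-dimethylbutanoate
Product: 35 (3S)-3-hydroxy-2,2-dimethylbutanoic acid
Conditions: LiOH·H2O, MeOH/H2O, 40 °C; then 1 M HCl
Reagents that add atoms: lithium hydroxide [Li+].[OH-]
Why: Saponification of the hindered ester; the carbinol centre is not epimerisable because the α-carbon is quaternary.

Step 24
Reactants: 35 (3S)-3-hydroxy-2,2-dimethylbutanoic acid
Product: 37 (3S)-2,2-dimethyl-3-(triethylsilyloxy)butanoic acid, via bis-silyl derivative 36 (not isolated)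
Conditions: TESCl (2.2 equiv), imidazole, DMF, 0 °C to rt; then K2CO3 (cat.), THF/H2O, 0 °C
Reagents that add atoms: chlorotriethylsilane CC[Si](Cl)(CC)CC
Why: Bis-silylation followed by selective hydrolysis of the labile silyl ester leaves the TES ether.

**Endgame**

Step 25
Reactants: 37 (3S)-2,2-dimethyl-3-(triethylsilyloxy)butanoic acid; 31 spiroketal-lactone alcohol
Product: 39 (3S)-2,2-dimethyl-3-(triethylsilyloxy)butanoate ester of 31, via acid chloride 38 (not isolated)
Conditions: 37, 1-chloro-N,N,2-trimethylprop-1-en-1-amine, CH2Cl2, 0 °C; then 31, DMAP (2 equiv), Et3N, CH2Cl2, 40 °C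
Reagents that add atoms: none
Why: DMAP-catalysed acylation of the only free hydroxyl with a neutral-generated acid chloride proceeds with retention at the carbinol carbon, which already has the required configuration.

Step 26
Reactants: 39 (3S)-2,2-dimethyl-3-(triethylsilyloxy)butanoate ester of 31
Product: 40 target, the (3S)-3-hydroxy-2,2-dimethylbutanoate ester of 31
Conditions: HF·pyridine, pyridine/THF, 0 °C
Reagents that add atoms: none
Why: Fluoride-mediated cleavage of the TES ether under buffered conditions that avoid retro-aldol and acyl migration and leave the spiroketal lactone intact.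

**Compound list**

1 | methyl 3-methylbut-2-enoate | COC(=O)C=C(C)C | starting material
2 | methyl (2E)-3-methyl-4-oxobut-2-enoate | COC(=O)/C=C(\C)C=O | intermediate
3 | diisopinocampheylborinate of 4 | COC(=O)/C=C(\C)[C@@H](OB([C@@H]1C[C@@H]2C[C@H]([C@H]1C)C2(C)C)[C@@H]1C[C@@H]2C[C@H]([C@H]1C)C2(C)C)CC=C | intermediate
4 | methyl (2E,4S)-4-hydroxy-3-methylhepta-2,6-dienoate | COC(=O)/C=C(\C)[C@@H](O)CC=C | intermediate
5 | methyl (2E,4S)-4-(TBSO)-3-methylhepta-2,6-dienoate | COC(=O)/C=C(\C)[C@@H](O[Si](C)(C)C(C)(C)C)CC=C | intermediate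
6 | ozonide (1,2,4-trioxolane) of the terminal alkene of 5 | COC(=O)/C=C(\C)[C@@H](O[Si](C)(C)C(C)(C)C)CC1OCOO1 | intermediate
7 | methyl (2E,4S)-4-(TBSO)-6-hydroxy-3-methylhex-2-enoate | COC(=O)/C=C(\C)[C@@H](O[Si](C)(C)C(C)(C)C)CCO | intermediate
8 | methyl (2E,4S)-4-(TBSO)-6-iodo-3-methylhex-2-enoate | COC(=O)/C=C(\C)[C@@H](O[Si](C)(C)C(C)(C)C)CCI | intermediate
9 | [(3S,4E)-3-(TBSO)-6-methoxy-4-methyl-6-oxohex-4-en-1-yl]triphenylphosphonium iodide | COC(=O)/C=C(\C)[C@@H](O[Si](C)(C)C(C)(C)C)CC[P+](c1ccccc1)(c1ccccc1)c1ccccc1.[I-] | intermediate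
10 | but-3-en-1-ol | C=CCCO | starting material
11 | 1-[(but-3-en-1-yloxy)methyl]-4-methoxybenzene | C=CCCOCc1ccc(OC)cc1 | intermediate
12 | 4-[(4-methoxybenzyl)oxy]butane-1,2-diol (racemic) | OCC(O)CCOCc1ccc(OC)cc1 | intermediate
13 | 1-(TBSO)-4-[(4-methoxybenzyl)oxy]butan-2-ol (racemic) | CC(C)(C)[Si](C)(C)OCC(O)CCOCc1ccc(OC)cc1 | intermediate
14 | 1-(TBSO)-4-[(4-methoxybenzyl)oxy]butan-2-one | CC(C)(C)[Si](C)(C)OCC(=O)CCOCc1ccc(OC)cc1 | intermediate
15 | phosphorus ylide from 9 | COC(=O)/C=C(\C)[C@@H](O[Si](C)(C)C(C)(C)C)CC=P(c1ccccc1)(c1ccccc1)c1ccccc1 | intermediate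
16 | methyl (2E,4S,6Z)-4-(TBSO)-7-[(TBSO)methyl]-9-[(4-methoxybenzyl)oxy]-3-methylnona-2,6-dienoate | COC(=O)/C=C(\C)[C@@H](O[Si](C)(C)C(C)(C)C)C/C=C(\CO[Si](C)(C)C(C)(C)C)CCOCc1ccc(OC)cc1 | intermediate
17 | (2E,4S,6Z)-4-(TBSO)-7-[(TBSO)methyl]-9-[(4-methoxybenzyl)oxy]-3-methylnona-2,6-dienoic acid | OC(=O)/C=C(\C)[C@@H](O[Si](C)(C)C(C)(C)C)C/C=C(\CO[Si](C)(C)C(C)(C)C)CCOCc1ccc(OC)cc1 | intermediate
18 | acid chloride of 17 | ClC(=O)/C=C(\C)[C@@H](O[Si](C)(C)C(C)(C)C)C/C=C(\CO[Si](C)(C)C(C)(C)C)CCOCc1ccc(OC)cc1 | intermediate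
19 | (4S,6Z)-4-(TBSO)-7-[(TBSO)methyl]-9-[(4-methoxybenzyl)oxy]-3-methylidenenona-1,6-dien-1-one (vinylketene) | O=C=CC(=C)[C@@H](O[Si](C)(C)C(C)(C)C)C/C=C(\CO[Si](C)(C)C(C)(C)C)CCOCc1ccc(OC)cc1 | intermediate
20 | (1R,3S,5R,7S)-3-(TBSO)-7-[(TBSO)methyl]-7-{2-[(4-methoxybenzyl)oxy]ethyl}-2-methylidenebicyclo[3.1.1]heptan-6-one | C=C1[C@@H](O[Si](C)(C)C(C)(C)C)C[C@H]2C(=O)[C@@H]1[C@]2(CO[Si](C)(C)C(C)(C)C)CCOCc1ccc(OC)cc1 | intermediate
21 | tosylhydrazone of 20 | C=C1[C@@H](O[Si](C)(C)C(C)(C)C)C[C@H]2C(=NNS(=O)(=O)c3ccc(C)cc3)[C@@H]1[C@]2(CO[Si](C)(C)C(C)(C)C)CCOCc1ccc(OC)cc1 | intermediate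
22 | (1R,3S,5R,6S)-3-(TBSO)-6-[(TBSO)methyl]-6-{2-[(4-methoxybenzyl)oxy]ethyl}-2-methylidenebicyclo[3.1.1]heptane | C=C1[C@@H](O[Si](C)(C)C(C)(C)C)C[C@H]2C[C@@H]1[C@]2(CO[Si](C)(C)C(C)(C)C)CCOCc1ccc(OC)cc1 | intermediate
23 | 2-[(1R,3S,5R,6S)-3-(TBSO)-6-[(TBSO)methyl]-2-methylidenebicyclo[3.1.1]heptan-6-yl]ethan-1-ol | C=C1[C@@H](O[Si](C)(C)C(C)(C)C)C[C@H]2C[C@@H]1[C@]2(CO[Si](C)(C)C(C)(C)C)CCO | intermediate
24 | 2-[(1R,3S,5R,6S)-3-(TBSO)-6-[(TBSO)methyl]-2-methylidenebicyclo[3.1.1]heptan-6-yl]acetic acid | C=C1[C@@H](O[Si](C)(C)C(C)(C)C)C[C@H]2C[C@@H]1[C@]2(CO[Si](C)(C)C(C)(C)C)CC(=O)O | intermediate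
25 | S-ethyl 2-[(1R,3S,5R,6S)-3-(TBSO)-6-[(TBSO)methyl]-2-methylidenebicyclo[3.1.1]heptan-6-yl]ethanethioate | C=C1[C@@H](O[Si](C)(C)C(C)(C)C)C[C@H]2C[C@@H]1[C@]2(CO[Si](C)(C)C(C)(C)C)CC(=O)SCC | intermediate
26 | methyl (2R)-3-hydroxy-2-methylpropanoate | OC[C@@H](C)C(=O)OC | starting material
27 | methyl (2S)-3-iodo-2-methylpropanoate | IC[C@@H](C)C(=O)OC | intermediate
28 | [(2S)-3-methoxy-2-methyl-3-oxopropyl]zinc iodide | I[Zn]C[C@@H](C)C(=O)OC | intermediate
29 | methyl (2R)-5-[(1R,3S,5R,6S)-3-(TBSO)-6-[(TBSO)methyl]-2-methylidenebicyclo[3.1.1]heptan-6-yl]-2-methyl-4-oxopentanoate | C=C1[C@@H](O[Si](C)(C)C(C)(C)C)C[C@H]2C[C@@H]1[C@]2(CO[Si](C)(C)C(C)(C)C)CC(=O)C[C@@H](C)C(=O)OC | intermediate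
30 | methyl (2R)-5-[(1R,3S,5R,6S)-3-hydroxy-6-(hydroxymethyl)-2-methylidenebicyclo[3.1.1]heptan-6-yl]-2-methyl-4-oxopentanoate | C=C1[C@@H](O)C[C@H]2C[C@@H]1[C@]2(CO)CC(=O)C[C@@H](C)C(=O)OC | intermediate
31 | (1R,3S,5R,6S)-3-hydroxy-2-methylidenebicyclo[3.1.1]heptane with C6 = C8 of a (3R,5R)-3-methyl-1,6-dioxaspiro[4.4]nonan-2-one (core alcohol) | C=C1[C@@H](O)C[C@H]2C[C@@H]1[C@@]21CO[C@@]2(C[C@@H](C)C(=O)O2)C1 | intermediate
32 | methyl 3-oxobutanoate | COC(=O)CC(C)=O | starting material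
33 | methyl 2,2-dimethyl-3-oxobutanoate | COC(=O)C(C)(C)C(C)=O | intermediate
34 | methyl (3S)-3-hydroxy-2,2-dimethylbutanoate | COC(=O)C(C)(C)[C@H](C)O | intermediate
35 | (3S)-3-hydroxy-2,2-dimethylbutanoic acid | OC(=O)C(C)(C)[C@H](C)O | intermediate
36 | triethylsilyl (3S)-2,2-dimethyl-3-(triethylsilyloxy)butanoate | CC[Si](CC)(CC)OC(=O)C(C)(C)[C@H](C)O[Si](CC)(CC)CC | intermediate
37 | (3S)-2,2-dimethyl-3-(triethylsilyloxy)butanoic acid | OC(=O)C(C)(C)[C@H](C)O[Si](CC)(CC)CC | intermediate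
38 | (3S)-2,2-dimethyl-3-(triethylsilyloxy)butanoyl chloride | ClC(=O)C(C)(C)[C@H](C)O[Si](CC)(CC)CC | intermediate
39 | (3S)-2,2-dimethyl-3-(triethylsilyloxy)butanoate ester of 31 | C=C1[C@@H](OC(=O)C(C)(C)[C@H](C)O[Si](CC)(CC)CC)C[C@H]2C[C@@H]1[C@@]21CO[C@@]2(C[C@@H](C)C(=O)O2)C1 | intermediate
40 | (3S)-3-hydroxy-2,2-dimethylbutanoate ester of 31 (CNP0212779.5) | C=C1[C@@H](OC(=O)C(C)(C)[C@H](C)O)C[C@H]2C[C@@H]1[C@@]21CO[C@@]2(C[C@@H](C)C(=O)O2)C1 | target

**Step count**

Total: 26 steps. Longest linear sequence: 17 steps (steps 1–6, 11–17, 19, 20, 25, 26, from 1 to 40).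

**Steps most likely to fail**

Step 13. The alkene is deactivated by its allylic silyloxy group, and the sense of diastereocontrol by the C4-OTBS group is argued from sterics, not precedent. The fallback sets out from acid 17 and returns at ketone 20. Acid 17 is deconjugated with LiN(iPr)2 (2.2 equiv, THF, −78 °C, AcOH quench) to the 3-methylidene acid F1. F1 is condensed with pyrrolidine (EDC·HCl, HOBt, CH2Cl2) to pyrrolidine amide F2. Treatment with Tf2O and 2,6-di-tert-butyl-4-methylpyridine in 1,2-dichloroethane (0 to 80 °C) gives vinyl keteniminium triflate F3, which is far more electrophilic than the ketene. It undergoes the same intramolecular [2+2] at lower temperature to cyclobutaniminium triflate F4, and hydrolysis with aqueous NaHCO3 gives 20.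

Step 14. The hydrazone of a ketone flanked by two bridgeheads may form or reduce sluggishly. The fallback sets out from ketone 20 and returns at 22. NaBH4 in MeOH at 0 °C gives cyclobutanol F5 (either carbinol epimer serves). NaH, CS2 and MeI in THF convert it into S-methyl xanthate F6. Barton–McCombie radical deoxygenation (Bu3SnH, AIBN, toluene, 90 °C) then gives 22; the secondary cyclobutyl radical cannot usefully rearrange because closure onto the methylidene would create a housane.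

Step 20. The tertiary hemiketal hydroxyl may not displace methanol from the ester under acid mild enough for the methylidene-pinane skeleton. The fallback sets out from keto ester 29 and returns at 31. The ester is saponified first (LiOH·H2O, THF/H2O, 0 °C) to keto acid F7. HF·pyridine then liberates dihydroxy keto acid F8. As a γ-keto acid with a neighbouring CH2OH, F8 cyclodehydrates on concentration or brief warming in toluene to 31, replacing the transesterification by a dehydrative spiroketalisation under the same thermodynamic control.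

**Further compounds**

F1 | step 13 | (4S,6Z)-4-(TBSO)-7-[(TBSO)methyl]-9-[(4-methoxybenzyl)oxy]-3-methylidenenon-6-enoic acid | OC(=O)CC(=C)[C@@H](O[Si](C)(C)C(C)(C)C)C/C=C(\CO[Si](C)(C)C(C)(C)C)CCOCc1ccc(OC)cc1
F2 | step 13 | pyrrolidine amide of F1 | O=C(CC(=C)[C@@H](O[Si](C)(C)C(C)(C)C)C/C=C(\CO[Si](C)(C)C(C)(C)C)CCOCc1ccc(OC)cc1)N1CCCC1
F3 | step 13 | vinyl keteniminium triflate from F2 | C(=C=[N+]1CCCC1)C(=C)[C@@H](O[Si](C)(C)C(C)(C)C)C/C=C(\CO[Si](C)(C)C(C)(C)C)CCOCc1ccc(OC)cc1.[O-]S(=O)(=O)C(F)(F)F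
F4 | step 13 | cyclobutaniminium triflate (pyrrolidinium ylidene analogue of 20) | C=C1[C@@H](O[Si](C)(C)C(C)(C)C)C[C@H]2C(=[N+]3CCCC3)[C@@H]1[C@]2(CO[Si](C)(C)C(C)(C)C)CCOCc1ccc(OC)cc1.[O-]S(=O)(=O)C(F)(F)F
F5 | step 14 | cyclobutanol from reduction of 20 (carbinol epimer unspecified) | C=C1[C@@H](O[Si](C)(C)C(C)(C)C)C[C@H]2C(O)[C@@H]1[C@]2(CO[Si](C)(C)C(C)(C)C)CCOCc1ccc(OC)cc1
F6 | step 14 | S-methyl xanthate of F5 | C=C1[C@@H](O[Si](C)(C)C(C)(C)C)C[C@H]2C(OC(=S)SC)[C@@H]1[C@]2(CO[Si](C)(C)C(C)(C)C)CCOCc1ccc(OC)cc1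
F7 | step 20 | (2R)-5-[(1R,3S,5R,6S)-3-(TBSO)-6-[(TBSO)methyl]-2-methylidenebicyclo[3.1.1]heptan-6-yl]-2-methyl-4-oxopentanoic acid | C=C1[C@@H](O[Si](C)(C)C(C)(C)C)C[C@H]2C[C@@H]1[C@]2(CO[Si](C)(C)C(C)(C)C)CC(=O)C[C@@H](C)C(=O)O
F8 | step 20 | (2R)-5-[(1R,3S,5R,6S)-3-hydroxy-6-(hydroxymethyl)-2-methylidenebicyclo[3.1.1]heptan-6-yl]-2-methyl-4-oxopentanoic acid | C=C1[C@@H](O)C[C@H]2C[C@@H]1[C@]2(CO)CC(=O)C[C@@H](C)C(=O)O
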